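6.84: that many moles of starting material had gone per mole of initiator charged at the last reading of the spring run. Call this the yield per initiator, y: starting material reacted at the end, divided by initiator charged. The winter run, with 3.43 times the scavenger, gives 6.87, and its end reading differs from spring's by 0.1 percentage points against a scatter of 1 point.

all flasks: starting material 0.10 M; initiator 4.5 mM
- spring: reagent 0.095 M; scavenger 0.070 M; run made earlier
- winter: reagent 0.095 M; scavenger 0.24 M; run made earlier
- zeta: reagent 0.0950 M; scavenger 0.120 M; time 2.5 min
- gamma: reagent 0.0950 M; scavenger 0.180 M; time 2.5 min
- alpha: reagent 0.0950 M; scavenger 0.270 M; time 2.5 min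

| run | time / min | starting material / % | product / % |
|---|---|---|---|
| spring | 0.417 | 82.6 | 10.7 |
| spring | 0.833 | 76.7 | 16.1 |
| spring | 1.33 | 72.5 | 19.2 |
| spring | 1.50 | 69.8 | 20.2 |
| spring | 2.00 | 69.3 | 22.9 |
| spring | 2.50 | 69.2 | 20.7 |
| winter | 0.167 | 90.9 | 5.2 |
| winter | 0.500 | 81.2 | 12.1 |
| winter | 0.833 | 76.8 | 17.2 |
| winter | 1.33 | 73.8 | 20.1 |
| winter | 2.00 | 72.2 | 21.7 |
| winter | 2.50 | 69.1 | 21.6 |

(readings scatter by 1 percentage point)



- part of the starting material that has reacted at the end, zeta
- part of the starting material that has reacted at the end, gamma
- part of the starting material that has reacted at the end, alpha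
- what raising the concentration of scavenger from its lowest to its highest value here does to the part of the starting material that has reacted (changes below 5 percentage points count as none) (it falls / it rises / no change)

Now watch the winter run in slow motion. In the first instants you lose 9.10% of the starting material by 0.167 min, a rate of 0.0545 M min⁻¹. In the middle, from 0.833 min to 1.33 min, the rate reads 0.00604 M min⁻¹, so the ratio of the two reads 9.02, a rough figure because it rests on scattered readings. Yet 73.8% of the starting material still stands there, so its own loss does not account for that fall.

At the end the spring run reads 69.3% and then 69.2%, which is flat within the scatter. Its product is 0.0207 M against 0.095 M of reagent charged, so reagent does not look short either. I therefore treat the initiator, the smallest charge at 4.5 mM, as the limiting reagent.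

My rule, for the reagent charge and the time of these runs, is that the part reacted equals y times initiator over starting material, and y carries the scatter of the reading it came from. For zeta, gamma and alpha, which share those charges, it gives 30.8%. Alpha's 0.270 M of scavenger lies beyond the 0.24 M tried, so that flask is a small extrapolation.

The forecast gave 30.8%, 30.8% and 30.8%, no change, holding that “scavenger affects neither the rate nor the final extent”.

The flasks give 30.4%, 30.4% and 30.4%, a shift of 0.031 points across the scavenger range, so no change.

    initiator → 2 initiating radical (k = 0.0330 s⁻¹)
    starting material + initiating radical → capped initiator + first chain carrier (k = 1.50 × 10⁵ L mol⁻¹ s⁻¹)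
    reagent + first chain carrier → product + second chain carrier (k = 7900 L mol⁻¹ s⁻¹)
    starting material + second chain carrier → released group + first chain carrier (k = 47000 L mol⁻¹ s⁻¹)
    first chain carrier → ended carrier (k = 200 s⁻¹)
    2 second chain carrier → ended chains A (k = 2.40 × 10⁷ L mol⁻¹ s⁻¹)
    2 first chain carrier → ended chains B (k = 8.00 × 10⁷ L mol⁻¹ s⁻¹)
    reagent + released group ⇌ idle adduct, settled at all times (K = 52.0 L mol⁻¹)
    scavenger + released group → scavenged by-product (k = 40.0 L mol⁻¹ s⁻¹)
    released group → by-product carried off (k = 0.580 s⁻¹)

In zeta, y comes to 6.75, with 0.71% of the initiator left at 2.50 min against 70% of the starting material. Now take a neighbour of zeta charged with 0.040 M of starting material. The y of 6.84 on the same 4.5 mM of initiator gives 77.0% reacted. That neighbour flask reacts 74.6%, and at its end product holds 52.8% of the starting material charged.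

Readings and results were computed from invented constants, and the scatter is random.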